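The runs stem from a simulated flask with constants of no real substance.

Time came first: flasks eta and epsilon are to be read at 8.0 d, but the earlier runs stop at 6.00 d, so the meeting had to carry the readings past their last point.

| flask | left-handed substrate | right-handed substrate | partner | protic impurity | free catalyst | stray impurity | remark | time |
|---|---|---|---|---|---|---|---|---|
| winter | 26 mM | 26 mM | 0.60 equiv (fed, over 12 h) | 1.3 mM | 0.17 mol% | 29 µM | run made earlier |  |
| dusk | 26 mM | 26 mM | 0.60 equiv (fed, over 12 h) | 1.3 mM | 0.23 mol% | 29 µM | run made earlier |  |
| summer | 26 mM | 26 mM | 0.60 equiv (fed, over 12 h) | 1.3 mM | 0.25 mol% | 29 µM | run made earlier |  |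
| eta | 26 mM | 26 mM | 0.600 equiv (fed, over 12 h) | 1.30 mM | 0.2 mol% | 29 µM |  | 8.0 d |
| epsilon | 26 mM | 26 mM | 0.600 equiv (fed, over 12 h) | 1.30 mM | 0.3 mol% | 29 µM |  | 8.0 d |

| run | time / d | right-handed substrate / % | left-handed substrate / % | left-handed product / % |
|---|---|---|---|---|
| winter | 0.500 | 51.2 | 49.0 | 0.2 |
| winter | 1.25 | 49.8 | 47.0 | 6.3 |
| winter | 2.50 | 49.8 | 43.1 | 7.6 |
| winter | 4.00 | 49.8 | 39.5 | 8.4 |
| winter | 6.00 | 50.0 | 39.4 | 12.8 |
| dusk | 1.04 | 50.6 | 44.6 | 4.4 |
| dusk | 2.50 | 47.1 | 39.6 | 8.7 |
| dusk | 3.00 | 49.1 | 36.8 | 10.3 |
| dusk | 5.00 | 49.8 | 35.8 | 12.1 |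
| dusk | 6.00 | 48.4 | 34.5 | 16.6 |
| summer | 0.500 | 49.2 | 46.3 | 1.7 |
| summer | 1.25 | 50.1 | 42.9 | 5.0 |
| summer | 2.50 | 51.6 | 38.6 | 10.9 |
| summer | 4.00 | 48.6 | 37.3 | 11.2 |
| summer | 6.00 | 49.9 | 33.0 | 19.0 |

(scatter of a reading: 1 percentage point)

- free catalyst is single-handed; left-handed substrate and right-handed substrate are mirror images of each other, charged as a racemate, each of them at the stated concentration
- the earlier runs were read with a standard deviation of 1 percentage point
- an excess is below zero if the other one leads

- the winner by excess of right-handed substrate over left-handed substrate among what is left of the two; "neither" if no more than 2 percentage points parts them (eta / epsilon / neither)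
- excess of right-handed substrate over left-handed substrate among what is left of the two at the end, eta
- excess of right-handed substrate over left-handed substrate among what is left of the two at the end, epsilon

The process chemist began with the charge. She took each partner to remove one substrate molecule and assumed one partner lost per protic impurity, so of the 15.6 mM of [partner] fed, 14.3 mM stays usable; against 26 mM of left-handed substrate, partner is the limiting reagent. The right-handed substrate stood near its charge in the readings (49.9% in summer at 6.00 d), so she counted the usable partner against the left-handed substrate. She proposed working with the fraction left, left-handed over right-handed substrate, and gave its floor as 45.0%, the fraction left once the usable partner is spent on left-handed substrate. The excess is one minus that fraction over one plus it, which puts the ceiling at 37.9%.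

The kineticist took the height above the floor, as a share of its starting height, to decay exponentially, with one time constant per flask. Winter, read at 6.00 d, has a fraction left of 78.8%, hence 12.3 d. Summer has 66.1%, hence 6.27 d, about twice as fast on 1.47 times the loading. The chair suspected the stray impurity, whose 29 µM is less than the 44.2 µM of winter catalyst but not small. Readings scatter by 1 percentage point, so the meeting drew one straight line of rate against loading through winter and summer.

My own reckoning follows that line. Time over time constant at 8.0 d comes to 0.884 for eta and 1.67 for epsilon. The fractions left are then 67.7% and 55.4%, and the excesses 19.2% and 28.7%, so epsilon wins by 9.5 points.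

The forecast, noting “Curves decelerate”, gave 16% for eta, 27% for epsilon and epsilon as winner.

The flasks give 18.9% for eta and 26.9% for epsilon, so epsilon wins; my epsilon figure of 28.7% is higher than the flask's.

    partner ⇌ dormant form (K = 1.80, k = 0.467 h⁻¹)
    partner + catalyst intermediate A → free catalyst + left-handed product (k = 674 M⁻¹ h⁻¹)
    partner + protic impurity → quenched reagent (k = 244 M⁻¹ h⁻¹)
    free catalyst + left-handed substrate ⇌ catalyst intermediate A (K = 560 M⁻¹, k = 1.08 × 10⁵ M⁻¹ h⁻¹)
    free catalyst + stray impurity → spent catalyst (k = 16500 M⁻¹ h⁻¹)
    partner + catalyst intermediate B → free catalyst + right-handed product (k = 251 M⁻¹ h⁻¹)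
    free catalyst + right-handed substrate ⇌ catalyst intermediate B (K = 72.0 M⁻¹, k = 18600 M⁻¹ h⁻¹)

Flask epsilon ends with a fraction left of 57.7%, above the floor of 45.0%, and 4.9% of its partner is still free. The neighbouring flask is epsilon with 0.75 mol% of catalyst and the same partner, so floor and ceiling stay put. Its usable partner equals 27.5% of both substrates charged, and at 8.00 d its left-handed and right-handed products together hold 27.4%, with 0.11% of the partner free. Its fraction left stands at 50.0%, and its excess is 33.4%, less than the ceiling of 37.9%.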